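**Conventions.** Target numbering is used throughout: indane C1 carries the 4-hydroxyphenyl ring, C2 the 3,5-dihydroxyphenyl ring, C3 the exocyclic alkene; primed locants belong to the dihydrobenzofuran (O1', C2', C3', C3a', C5'). In the indanones 22 and 23 the ketone carbon (C1 by nomenclature) is C3 of the target. Compounds 1–28 are numbered in the order of the steps.

## The problem

The target 28 is a resveratrol trimer. A trans-1,2-diarylindane, hydroxylated at C5 and C7, is tied through an exocyclic E double bond at C3 to a CH group on C5' of a trans-2-(4-hydroxyphenyl)-3-(3,5-dihydroxyphenyl)-2,3-dihydrobenzofuran. The four stereocentres fall into two pairs, 1S,2S and 2'R,3'R. Within each pair one centre can set the other, since trans is the more stable arrangement on both five-membered rings. The pairs are separated by the alkene and a benzene ring and cannot instruct each other, so each half needs its own absolute control and the halves should meet late. C2–H is allylic and doubly benzylic, and the isomer with the double bond inside the ring is a more stable tetrasubstituted indene that erases C2, so the alkene must be made and kept under non-equilibrating conditions. The C2'–O1' bond is a benzylic ether para to an oxygenated ring: it ionises under acid, and a carbanion at C3' expels O1' by β-elimination. Eight free phenols rule out late oxidants and demand a cold, non-reductive deprotection. In the indane, C3 is meta to both ring oxygens and C1 is ortho/para to them, so the five-membered ring has to be closed at C1–C7a by an aryl metal, not by acylation at C3–C3a. The feature that opens the key step is that C3' is bonded to C2' (bearing O1' and the 4-hydroxyphenyl ring) and to the benzo carbon C3a'. This is the connectivity left when the fused aryl carbon of a 2-arylchroman-4-one shifts from the carbonyl carbon to C3; the old carbonyl carbon stays on C3' as a carboxyl group, the placeholder for the 3,5-dihydroxyphenyl ring, and C5' (para to O1') maps onto C6 of the chromanone.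

## Retrosynthesis

**28 from 27 (eight O–benzyl bonds).** No skeletal bond is cut. Methyl ethers would need BBr3 at room temperature for hours, and C2'–O1' is itself an aryl benzyl ether para to an alkoxy group that can open and eliminate under such treatment. Hydrogenolysis would reduce the alkene. Benzyl ethers fall at −78 °C to BCl3 with pentamethylbenzene as cation trap, so all eight phenols are carried as benzyl ethers in 27. The forward step must leave the alkene, C2–H and C2'–O1' alone.

**27 from 26, and 26 from 17 and 23 (C3=CH, then C3–CH2).** The alkene is traced to the tertiary carbinol 26, and its C3–CH2 bond is cut between ketone 23 and the benzylic chloride 17. Three neighbouring cuts were weighed: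
- A phosphorus ylide on 23 would meet a hindered, easily enolised α-aryl ketone.
- A Heck arylation of the methylene indane has two β-hydrogens to choose from.
- A cut at CH–C5' needs a geometrically defined alkenyl metal on the indane.

The chosen cut divides the molecule into halves of similar size, each carrying one complete pair of stereocentres. The forward steps must add without losing the ketone to enolisation (organocerium) and must dehydrate away from C2. Addition anti to the C2 aryl group puts OH trans to C2–H, so a syn elimination can only reach the exocyclic CH2.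

**23 from 22 and 10; 22 from 21; 21 from 19 and 20; 19 from 18.** The C2–aryl bond is cut as a palladium enolate arylation; trans follows from equilibration of the α-aryl ketone. C1–C7a is cut as an enantioselective reductive Heck closure of the 2'-bromochalcone 21. The bromine of 19 enters by electrophilic substitution at the position ortho/para to both ether oxygens, which is exactly the carbon that must bond, so regiochemistry and ring-closure site are fixed together. An acid-mediated Nazarov closure of the unbrominated chalcone forms the same bond but is racemic. This reduces 23 to three catalogue aromatics (18, 20, 10).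

**17 from 16, 16 from 15, 15 from 13 (C5'–CH2, and the protecting-group change).** The one-carbon arm is cut back to the aryl bromide 15, which accepts a hydroxymethyl group by Stille coupling; chlorination gives 17. The bromine has been in place since the chromone. The mesylate that steers the key step is exchanged for benzyl at 13, where there is no enolisable position next to O1' and before any Grignard reagent is made. The methyl protons of a mesylate would not survive a benzylic Grignard reagent.

**13 from 9 and 10; 9 from 8; 8 from 7 (C3'–aryl).** The 3,5-dioxygenated ring is attached by decarboxylative arylation of the redox-active ester 9. The C3' radical is planar, so the aryl group enters anti to the C2' aryl group whatever the configuration of the acid. Iron is chosen over nickel or palladium because it leaves C5'–Br and the aryl mesylate alone. Polar alternatives (ester enolate arylation, base hydrolysis) put negative charge on C3' and would eject O1', which is why the ester is cleaved with Me3SnOH.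

**7 from 4 (key disconnection: C3'–C3a' broken, C3a' returned to the ester carbon).** Undoing the 1,2-aryl shift turns the dihydrobenzofuran ester 7 into the flavanone 4. Direct routes to trans-2,3-diaryl dihydrobenzofurans were set against this:
- Oxidative phenol–stilbene coupling gives no absolute control.
- Carbene C–H insertion gives the cis ester and needs a diazo compound.

The flavanone needs one stereocentre, made in one catalytic step, and that centre then sets C3'. The forward reaction must move the fused aryl carbon, not the C2 aryl group, and must never make C2 planar.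

**4 from 2 and 3; 2 from 1.** The C2–aryl bond is cut as an asymmetric conjugate addition of boronic acid 2 to 6-bromochromone 3. The divalent-palladium cycle has no zerovalent stage, so the bromide survives. The mesylate is put on the boronic acid 1 beforehand.

## Roads not taken

**Alternative 1: photochemical benzannulation onto a diarylcyclopentene.**
- Cut: the resorcinol ring of the indane itself (C3a–C4, C4–C5, C6–C7, C7–C7a), leaving a cyclopentene that already holds C1, C2 and an oxygenated C3.
- Forward key step: irradiation of diazo ketone A2 with ethoxyacetylene A3. Wolff shift, [2+2] addition of the alkyne to the ketene, four-electron ring opening and six-electron closure give phenol A1.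
- Merits: all sp3 centres of the five-membered ring are fixed before the arene exists; ring fusion has no regiochemical choice; the two ring oxygens emerge differentiated.
- Weak points: A2 carries three contiguous stereocentres next to an unsaturated diazo ketone and is harder to make than indanone 23. The ring built is one that can be bought with the right substitution (18). Carbene and ketene intermediates sit beside two electron-rich aryl rings and a doubly benzylic C–H. A1 still needs desilylation, oxidation and ether exchange before it can play the role of 23. Nothing is said about the dihydrobenzofuran.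
- Comparison: Alternative 1 is better in that no epimerisable α-aryl ketone is present while stereochemistry is being set. The chosen plan sets against this four catalytic steps from catalogue compounds to 23, with the bromine of 19 giving the same regiochemical certainty.

**Alternative 2: coumalate benzannulation of a diaryl butyrolactone.**
- Cut: the benzo ring of the dihydrobenzofuran (C3a'–C4' and C7a'–C7').
- Forward key step: the silyl ketene acetal A6 of lactone A5 adds to methyl coumalate A7. Loss of CO2 and silanol aromatises the adduct to benzoate A4.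
- Merits: the ester of A4 is the arm carbon at C5' in a useful oxidation state, which would save the Stille step. No oxidant is needed, and the 4-methoxyphenyl ring needs no sulfonate detour. In these respects it is shorter than the chosen plan after the key step.
- Weak points: A5 has both stereocentres and needs its own asymmetric synthesis of several steps. The aromatisation has two leaving groups on C7a', silanolate and the ring alkoxide; loss of the latter opens the ring for good. Regiochemistry of the cycloaddition must put the ester para to O1'.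
- Comparison: the chosen plan sets against the saved arm step a one-step catalytic asymmetric entry (2 + 3 → 4), a ring contraction documented on flavanones, and a single stereocentre that controls the second.

**Alternative 3: rhodium 1,4-shift isomerisation to the indanone.**
- Cut: C1–C7a of the indane, as in the chosen plan, but from a C–H bond.
- Forward key step: [Rh(OH)(cod)]2 with a chiral bisphosphine converts racemic propargyl alcohol A9 into indanone A8. The sequence is β-hydride elimination, alkyne hydrorhodation, 1,4-shift of rhodium to the ortho carbon and enantioselective aryl addition.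
- Merits: redox-neutral, halogen-free, and two steps from an aldehyde and an alkyne. This is one step shorter than steps 10–12 here and the better route in atom economy.
- Weak points: the rhodium must migrate to a C–H flanked by an ether and the acyl group. The alkyne substituent is an aryl group, so the enantio-determining addition is to a chalcone-like enone, and simple redox isomerisation competes. It serves only the indane half.
- Comparison: it could replace steps 10–12 without touching the rest. The chosen plan keeps the bromide because it fixes the ring-closure site, and because the weight of the plan lies in the dihydrobenzofuran, which Alternative 3 does not address.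

Key step: step 3

## Route

Assumption: the ligand enantiomers named in steps 2 and 12 are those expected to give the 2R flavanone and the 3S indanone; if induction on these substrates runs the other way, the mirror-image ligand is used.
Assumption: 1,3-bis(benzyloxy)-5-bromobenzene (10) is taken as a catalogue compound.

Step 1
Reactants: 1 4-hydroxyphenylboronic acid
Product: 2 4-(methylsulfonyloxy)phenylboronic acid
Conditions: MsCl, Et3N, THF, 0 °C; aq. HCl work-up
Reagents that add atoms: methanesulfonyl chloride, CS(=O)(=O)Cl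
Why: O-sulfonylation of the phenol; any mixed anhydride at boron is hydrolysed back to the boronic acid on acidic work-up.

Step 2
Reactants: 2 4-(methylsulfonyloxy)phenylboronic acid; 3 6-bromochromone
Product: 4 (R)-6-bromo-2-[4-(methylsulfonyloxy)phenyl]chroman-4-one
Conditions: Pd(OCOCF3)2, (S)-t-BuPyOx, NH4PF6, H2O, ClCH2CH2Cl, 60 °C
Reagents that add atoms: none
Why: Asymmetric conjugate addition of an arylboronic acid to a chromone on divalent palladium with a pyridine–oxazoline ligand (transmetalation, enantio-determining insertion of C2=C3, protonolysis of the palladium enolate). The ligand sets C2. No zerovalent palladium is formed, so the bromide and the mesylate should survive.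

Step 3
Reactants: 4 (R)-6-bromo-2-[4-(methylsulfonyloxy)phenyl]chroman-4-one
Product: 7 methyl (2R,3R)-5-bromo-2-[4-(methylsulfonyloxy)phenyl]-2,3-dihydrobenzofuran-3-carboxylate (trans), via methyl enol ether 5 (not isolated), via ortho ester 6 (not isolated)
Conditions: PhI(OAc)2, conc. H2SO4, HC(OMe)3, rt; then H2O
Reagents that add atoms: trimethyl orthoformate, COC(OC)OC; water, O
Why: Acid and the orthoformate turn the C4 ketone into its methyl enol ether 5; protonated PhI(OAc)2 attacks C3 on the face anti to the C2 aryl group and methanol caps C4, so that a phenyl-λ3-iodanyl group sits equatorial on C3 beside a dimethyl ketal. The C4–C4a ring bond is antiperiplanar to this C3–I bond, and the fused aryl carbon C4a shifts from C4 to C3 through a bridged phenonium-type transition state as iodobenzene leaves; C4 becomes a dimethoxycarbenium ion that methanol takes up as ortho ester 6, hydrolysed to the methyl ester on aqueous work-up. The closest known reaction type is the trivalent-iodine (or thallium trinitrate) oxidative ring contraction of flavanones in trimethyl orthoformate, a relative of the 1,2-aryl shift of α-halo aryl ketone ketals. The five-membered ring is closed not by cyclisation but by this 1,2-shift: the pyranone contracts from six to five as C3–C3a forms and C4–C4a breaks, and C2 with its oxygen and aryl group is never planar, so its R configuration is carried over. The new stereocentre C3 is set by C2: iodane anti to the aryl group and migration with inversion at C3 place the ester trans, which is also the more stable arrangement. The step needs migration of the fused aryl carbon in preference to a 2,3-shift of the C2 aryl group (isoflavone) and to loss of the C2 proton (flavone). The diequatorial conformer, the ring oxygen ortho to the migrating carbon and the electron-poor mesyloxyphenyl ring (a poor migrating group) all favour the contraction. Bromide and mesylate are inert to the oxidant.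

Step 4
Reactants: 7 methyl (2R,3R)-5-bromo-2-[4-(methylsulfonyloxy)phenyl]-2,3-dihydrobenzofuran-3-carboxylate
Product: 8 (2R,3R)-5-bromo-2-[4-(methylsulfonyloxy)phenyl]-2,3-dihydrobenzofuran-3-carboxylic acid
Conditions: Me3SnOH, ClCH2CH2Cl, 80 °C; aq. HCl wash
Reagents that add atoms: trimethyltin hydroxide, C[Sn](C)(C)O
Why: Neutral tin-hydroxide cleavage of a methyl ester. It avoids the ester enolate, which would expel O1' by β-elimination and destroy C2; the aryl mesylate is not attacked.

Step 5
Reactants: 8 (2R,3R)-5-bromo-2-[4-(methylsulfonyloxy)phenyl]-2,3-dihydrobenzofuran-3-carboxylic acid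
Product: 9 1,3-dioxoisoindolin-2-yl (2R,3R)-5-bromo-2-[4-(methylsulfonyloxy)phenyl]-2,3-dihydrobenzofuran-3-carboxylate
Conditions: N-hydroxyphthalimide, DIC, CH2Cl2, 0 °C to rt
Reagents that add atoms: N-hydroxyphthalimide, O=C1c2ccccc2C(=O)N1O
Why: Carbodiimide esterification to the redox-active ester, run without amine base so that the acidic C3 proton of the activated ester is not removed.

Step 6
Reactants: 9 1,3-dioxoisoindolin-2-yl (2R,3R)-5-bromo-2-[4-(methylsulfonyloxy)phenyl]-2,3-dihydrobenzofuran-3-carboxylate; 10 1,3-bis(benzyloxy)-5-bromobenzene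
Product: 13 (2R,3R)-3-[3,5-bis(benzyloxy)phenyl]-5-bromo-2-[4-(methylsulfonyloxy)phenyl]-2,3-dihydrobenzofuran (trans), via arylmagnesium bromide 11 (not isolated), via arylzinc chloride 12 (not isolated)
Conditions: 10, Mg, LiCl, THF; ZnCl2; then 9, Fe(acac)3, 1,2-bis(diphenylphosphino)benzene, THF/toluene, rt
Reagents that add atoms: none
Why: Iron-catalysed decarboxylative Negishi-type arylation of a secondary redox-active ester: electron transfer to the ester releases CO2 and phthalimide anion, and the C3 benzylic radical is captured by the aryl–iron species. The radical is planar, so the new C3 centre is set by C2, with the aryl group entering anti to the C2 aryl group (trans). The ring C2–O bond is orthogonal to the radical p orbital and should not fragment, and iron leaves the C–Br bond and the mesylate untouched.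

Step 7
Reactants: 13 (2R,3R)-3-[3,5-bis(benzyloxy)phenyl]-5-bromo-2-[4-(methylsulfonyloxy)phenyl]-2,3-dihydrobenzofuran
Product: 15 (2R,3R)-3-[3,5-bis(benzyloxy)phenyl]-2-[4-(benzyloxy)phenyl]-5-bromo-2,3-dihydrobenzofuran, via phenol 14 (not isolated)
Conditions: KOH, H2O/1,4-dioxane, 80 °C; then BnBr, Bu4NI, 50 °C
Reagents that add atoms: benzyl bromide, BrCc1ccccc1
Why: Alkaline hydrolysis of the aryl mesylate followed by Williamson benzylation of the phenoxide under phase transfer in the same flask. Compound 13 has no acidic C–H next to O1', so neither stereocentre is at risk.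

Step 8
Reactants: 15 (2R,3R)-3-[3,5-bis(benzyloxy)phenyl]-2-[4-(benzyloxy)phenyl]-5-bromo-2,3-dihydrobenzofuran
Product: 16 [(2R,3R)-3-[3,5-bis(benzyloxy)phenyl]-2-[4-(benzyloxy)phenyl]-2,3-dihydrobenzofuran-5-yl]methanol
Conditions: Bu3SnCH2OH, Pd(PPh3)4, 1,4-dioxane, 100 °C
Reagents that add atoms: (tributylstannyl)methanol, OC[Sn](CCCC)(CCCC)CCCC
Why: Migita–Kosugi–Stille hydroxymethylation of the aryl bromide; neutral conditions, benzyl ethers and both stereocentres are spectators.

Step 9
Reactants: 16 [(2R,3R)-3-[3,5-bis(benzyloxy)phenyl]-2-[4-(benzyloxy)phenyl]-2,3-dihydrobenzofuran-5-yl]methanol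
Product: 17 (2R,3R)-3-[3,5-bis(benzyloxy)phenyl]-2-[4-(benzyloxy)phenyl]-5-(chloromethyl)-2,3-dihydrobenzofuran
Conditions: SOCl2, cat. DMF, CH2Cl2, 0 °C; used crude
Reagents that add atoms: thionyl chloride, O=S(Cl)Cl
Why: Chlorination of an electron-rich (para-alkoxy) benzylic alcohol through its chlorosulfite; the chloride is reactive and is taken on without chromatography.

Step 10
Reactants: 18 1-[3,5-bis(benzyloxy)phenyl]ethan-1-one
Product: 19 1-[3,5-bis(benzyloxy)-2-bromophenyl]ethan-1-one
Conditions: NBS, MeCN, 0 °C to rt, dark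
Reagents that add atoms: N-bromosuccinimide, O=C1CCC(=O)N1Br
Why: Electrophilic aromatic bromination at C2, ortho and para to the two ether oxygens and less hindered than C4 between them. A polar solvent without acid or radical initiator should suppress side-chain bromination.

Step 11
Reactants: 19 1-[3,5-bis(benzyloxy)-2-bromophenyl]ethan-1-one; 20 4-(benzyloxy)benzaldehyde
Product: 21 (E)-1-[3,5-bis(benzyloxy)-2-bromophenyl]-3-[4-(benzyloxy)phenyl]prop-2-en-1-one
Conditions: KOH, EtOH/THF, rt
Reagents that add atoms: none
Why: Claisen–Schmidt condensation; dehydration of the aldol gives the conjugated E enone.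

Step 12
Reactants: 21 (E)-1-[3,5-bis(benzyloxy)-2-bromophenyl]-3-[4-(benzyloxy)phenyl]prop-2-en-1-one
Product: 22 (S)-4,6-bis(benzyloxy)-3-[4-(benzyloxy)phenyl]indan-1-one
Conditions: Pd(OAc)2, (R)-3,5-Xyl-MeO-BIPHEP, HCO2H, iPr2NEt, ethylene glycol/DMF, 90 °C
Reagents that add atoms: none
Why: Enantioselective intramolecular reductive Heck reaction of a 2'-halochalcone: the aryl–palladium bond adds across the enone with the aryl carbon on the β-carbon, and the palladium enolate, which has no syn β-hydrogen, is reduced by formate. The bisphosphine sets C3 in the insertion; the hydrogen-bonding medium frees bromide from palladium so that the cationic, selective pathway operates.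

Step 13
Reactants: 22 (S)-4,6-bis(benzyloxy)-3-[4-(benzyloxy)phenyl]indan-1-one; 10 1,3-bis(benzyloxy)-5-bromobenzene
Product: 23 (2S,3S)-4,6-bis(benzyloxy)-2-[3,5-bis(benzyloxy)phenyl]-3-[4-(benzyloxy)phenyl]indan-1-one (trans)
Conditions: Pd(OAc)2, XPhos, NaOtBu, toluene, 80 °C; aq. NH4Cl
Reagents that add atoms: none
Why: Palladium-catalysed α-arylation of a ketone enolate, a known stereoselective reaction of 3-aryl-1-indanones. C2 is set by C3 through equilibration of the acidic α-aryl ketone to the trans isomer; C3 is not enolisable and keeps its configuration, and the bulky ligand should hold the reaction at monoarylation.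

Step 14
Reactants: 17 (2R,3R)-3-[3,5-bis(benzyloxy)phenyl]-2-[4-(benzyloxy)phenyl]-5-(chloromethyl)-2,3-dihydrobenzofuran; 23 (2S,3S)-4,6-bis(benzyloxy)-2-[3,5-bis(benzyloxy)phenyl]-3-[4-(benzyloxy)phenyl]indan-1-one
Product: 26 (1R,2S,3S)-4,6-bis(benzyloxy)-2-[3,5-bis(benzyloxy)phenyl]-3-[4-(benzyloxy)phenyl]-1-{[(2R,3R)-3-[3,5-bis(benzyloxy)phenyl]-2-[4-(benzyloxy)phenyl]-2,3-dihydrobenzofuran-5-yl]methyl}indan-1-ol, via benzylmagnesium chloride 24 (not isolated), via benzylcerium dichloride 25 (not isolated)
Conditions: 17, Mg, LiCl, THF, 0 °C (slow addition); CeCl3, THF, −78 °C; then 23, −78 to 0 °C; aq. NH4Cl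
Reagents that add atoms: none
Why: Organocerium addition of a benzylic Grignard reagent to an easily enolised α-aryl ketone; the cerium reagent is nucleophilic but weakly basic. Attack anti to the C2 aryl group should give the 1R carbinol with OH cis to that aryl group and trans to C2–H, a centre that is lost in step 15 but directs it.

Step 15
Reactants: 26 (1R,2S,3S)-4,6-bis(benzyloxy)-2-[3,5-bis(benzyloxy)phenyl]-3-[4-(benzyloxy)phenyl]-1-{[(2R,3R)-3-[3,5-bis(benzyloxy)phenyl]-2-[4-(benzyloxy)phenyl]-2,3-dihydrobenzofuran-5-yl]methyl}indan-1-ol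
Product: 27 (2R,3R)-5-[(E)-{(2S,3S)-4,6-bis(benzyloxy)-2-[3,5-bis(benzyloxy)phenyl]-3-[4-(benzyloxy)phenyl]-2,3-dihydro-1H-inden-1-ylidene}methyl]-3-[3,5-bis(benzyloxy)phenyl]-2-[4-(benzyloxy)phenyl]-2,3-dihydrobenzofuran
Conditions: Burgess reagent, toluene, rt to 50 °C
Reagents that add atoms: none
Why: Burgess dehydration by syn elimination of the tertiary sulfamate. C2–H lies on the face opposite to the leaving group, so only the exocyclic CH2 can deliver a hydrogen and the double bond should form outside the ring under neutral conditions. The transition state that turns the dihydrobenzofuranyl group away from the peri C4–H of the fused ring gives the E isomer.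

Step 16
Reactants: 27 (2R,3R)-5-[(E)-{(2S,3S)-4,6-bis(benzyloxy)-2-[3,5-bis(benzyloxy)phenyl]-3-[4-(benzyloxy)phenyl]-2,3-dihydro-1H-inden-1-ylidene}methyl]-3-[3,5-bis(benzyloxy)phenyl]-2-[4-(benzyloxy)phenyl]-2,3-dihydrobenzofuran
Product: 28 (1S,2S)-3-{(E)-[(2R,3R)-3-(3,5-dihydroxyphenyl)-2-(4-hydroxyphenyl)-2,3-dihydrobenzofuran-5-yl]methylidene}-2-(3,5-dihydroxyphenyl)-1-(4-hydroxyphenyl)indane-5,7-diol (CNP0184753.1)
Conditions: BCl3, pentamethylbenzene, CH2Cl2, −78 °C; MeOH quench
Reagents that add atoms: none
Why: Lewis-acid cleavage of aryl benzyl ethers with a non-basic cation scavenger, the standard mild debenzylation for stilbene-derived polyphenols. At −78 °C the benzyl cations should go to pentamethylbenzene rather than to the resorcinol rings or the alkene, and the alkene and the C2'–O1' ether should be preserved.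

## Compound list

1 | 4-hydroxyphenylboronic acid | OB(O)c1ccc(O)cc1 | starting material
2 | 4-(methylsulfonyloxy)phenylboronic acid | CS(=O)(=O)Oc1ccc(B(O)O)cc1 | intermediate
3 | 6-bromochromone | O=c1ccoc2ccc(Br)cc12 | starting material
4 | (R)-6-bromo-2-[4-(methylsulfonyloxy)phenyl]chroman-4-one | O=C1C[C@H](c2ccc(OS(C)(=O)=O)cc2)Oc2ccc(Br)cc12 | intermediate
5 | (R)-6-bromo-4-methoxy-2-[4-(methylsulfonyloxy)phenyl]-2H-chromene | COC1=C[C@H](c2ccc(OS(C)(=O)=O)cc2)Oc2ccc(Br)cc12 | intermediate
6 | (2R,3R)-5-bromo-2-[4-(methylsulfonyloxy)phenyl]-3-(trimethoxymethyl)-2,3-dihydrobenzofuran | Brc1ccc2c(c1)[C@@H](C(OC)(OC)OC)[C@H](c1ccc(OS(C)(=O)=O)cc1)O2 | intermediate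
7 | methyl (2R,3R)-5-bromo-2-[4-(methylsulfonyloxy)phenyl]-2,3-dihydrobenzofuran-3-carboxylate | Brc1ccc2c(c1)[C@@H](C(=O)OC)[C@H](c1ccc(OS(C)(=O)=O)cc1)O2 | intermediate
8 | (2R,3R)-5-bromo-2-[4-(methylsulfonyloxy)phenyl]-2,3-dihydrobenzofuran-3-carboxylic acid | Brc1ccc2c(c1)[C@@H](C(=O)O)[C@H](c1ccc(OS(C)(=O)=O)cc1)O2 | intermediate
9 | 1,3-dioxoisoindolin-2-yl (2R,3R)-5-bromo-2-[4-(methylsulfonyloxy)phenyl]-2,3-dihydrobenzofuran-3-carboxylate | Brc1ccc2c(c1)[C@@H](C(=O)ON1C(=O)c3ccccc3C1=O)[C@H](c1ccc(OS(C)(=O)=O)cc1)O2 | intermediate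
10 | 1,3-bis(benzyloxy)-5-bromobenzene | Brc1cc(OCc2ccccc2)cc(OCc2ccccc2)c1 | starting material
11 | [3,5-bis(benzyloxy)phenyl]magnesium bromide | Br[Mg]c1cc(OCc2ccccc2)cc(OCc2ccccc2)c1 | intermediate
12 | [3,5-bis(benzyloxy)phenyl]zinc chloride | Cl[Zn]c1cc(OCc2ccccc2)cc(OCc2ccccc2)c1 | intermediate
13 | (2R,3R)-3-[3,5-bis(benzyloxy)phenyl]-5-bromo-2-[4-(methylsulfonyloxy)phenyl]-2,3-dihydrobenzofuran | Brc1ccc2c(c1)[C@@H](c1cc(OCc3ccccc3)cc(OCc3ccccc3)c1)[C@H](c1ccc(OS(C)(=O)=O)cc1)O2 | intermediate
14 | 4-[(2R,3R)-3-[3,5-bis(benzyloxy)phenyl]-5-bromo-2,3-dihydrobenzofuran-2-yl]phenol (formed as its potassium salt) | Brc1ccc2c(c1)[C@@H](c1cc(OCc3ccccc3)cc(OCc3ccccc3)c1)[C@H](c1ccc(O)cc1)O2 | intermediate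
15 | (2R,3R)-3-[3,5-bis(benzyloxy)phenyl]-2-[4-(benzyloxy)phenyl]-5-bromo-2,3-dihydrobenzofuran | Brc1ccc2c(c1)[C@@H](c1cc(OCc3ccccc3)cc(OCc3ccccc3)c1)[C@H](c1ccc(OCc3ccccc3)cc1)O2 | intermediate
16 | [(2R,3R)-3-[3,5-bis(benzyloxy)phenyl]-2-[4-(benzyloxy)phenyl]-2,3-dihydrobenzofuran-5-yl]methanol | OCc1ccc2c(c1)[C@@H](c1cc(OCc3ccccc3)cc(OCc3ccccc3)c1)[C@H](c1ccc(OCc3ccccc3)cc1)O2 | intermediate
17 | (2R,3R)-3-[3,5-bis(benzyloxy)phenyl]-2-[4-(benzyloxy)phenyl]-5-(chloromethyl)-2,3-dihydrobenzofuran | ClCc1ccc2c(c1)[C@@H](c1cc(OCc3ccccc3)cc(OCc3ccccc3)c1)[C@H](c1ccc(OCc3ccccc3)cc1)O2 | intermediate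
18 | 1-[3,5-bis(benzyloxy)phenyl]ethan-1-one | CC(=O)c1cc(OCc2ccccc2)cc(OCc2ccccc2)c1 | starting material
19 | 1-[3,5-bis(benzyloxy)-2-bromophenyl]ethan-1-one | CC(=O)c1cc(OCc2ccccc2)cc(OCc2ccccc2)c1Br | intermediate
20 | 4-(benzyloxy)benzaldehyde | O=Cc1ccc(OCc2ccccc2)cc1 | starting material
21 | (E)-1-[3,5-bis(benzyloxy)-2-bromophenyl]-3-[4-(benzyloxy)phenyl]prop-2-en-1-one | O=C(/C=C/c1ccc(OCc2ccccc2)cc1)c1cc(OCc2ccccc2)cc(OCc2ccccc2)c1Br | intermediate
22 | (S)-4,6-bis(benzyloxy)-3-[4-(benzyloxy)phenyl]indan-1-one | c1ccc(COc2ccc([C@H]3c4c(OCc5ccccc5)cc(OCc5ccccc5)cc4C(=O)C3)cc2)cc1 | intermediate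
23 | (2S,3S)-4,6-bis(benzyloxy)-2-[3,5-bis(benzyloxy)phenyl]-3-[4-(benzyloxy)phenyl]indan-1-one | c1ccc(COc2ccc([C@H]3c4c(OCc5ccccc5)cc(OCc5ccccc5)cc4C(=O)[C@@H]3c3cc(OCc4ccccc4)cc(OCc4ccccc4)c3)cc2)cc1 | intermediate
24 | {[(2R,3R)-3-[3,5-bis(benzyloxy)phenyl]-2-[4-(benzyloxy)phenyl]-2,3-dihydrobenzofuran-5-yl]methyl}magnesium chloride | Cl[Mg]Cc1ccc2c(c1)[C@@H](c1cc(OCc3ccccc3)cc(OCc3ccccc3)c1)[C@H](c1ccc(OCc3ccccc3)cc1)O2 | intermediate
25 | {[(2R,3R)-3-[3,5-bis(benzyloxy)phenyl]-2-[4-(benzyloxy)phenyl]-2,3-dihydrobenzofuran-5-yl]methyl}cerium dichloride | Cl[Ce](Cl)Cc1ccc2c(c1)[C@@H](c1cc(OCc3ccccc3)cc(OCc3ccccc3)c1)[C@H](c1ccc(OCc3ccccc3)cc1)O2 | intermediate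
26 | (1R,2S,3S)-4,6-bis(benzyloxy)-2-[3,5-bis(benzyloxy)phenyl]-3-[4-(benzyloxy)phenyl]-1-{[(2R,3R)-3-[3,5-bis(benzyloxy)phenyl]-2-[4-(benzyloxy)phenyl]-2,3-dihydrobenzofuran-5-yl]methyl}indan-1-ol | c1ccc(COc2ccc([C@H]3c4c(OCc5ccccc5)cc(OCc5ccccc5)cc4[C@@](O)(Cc4ccc5c(c4)[C@@H](c4cc(OCc6ccccc6)cc(OCc6ccccc6)c4)[C@H](c4ccc(OCc6ccccc6)cc4)O5)[C@@H]3c3cc(OCc4ccccc4)cc(OCc4ccccc4)c3)cc2)cc1 | intermediate
27 | (2R,3R)-5-[(E)-{(2S,3S)-4,6-bis(benzyloxy)-2-[3,5-bis(benzyloxy)phenyl]-3-[4-(benzyloxy)phenyl]-2,3-dihydro-1H-inden-1-ylidene}methyl]-3-[3,5-bis(benzyloxy)phenyl]-2-[4-(benzyloxy)phenyl]-2,3-dihydrobenzofuran | c1ccc(COc2ccc([C@H]3c4c(OCc5ccccc5)cc(OCc5ccccc5)cc4/C(=C/c4ccc5c(c4)[C@@H](c4cc(OCc6ccccc6)cc(OCc6ccccc6)c4)[C@H](c4ccc(OCc6ccccc6)cc4)O5)[C@@H]3c3cc(OCc4ccccc4)cc(OCc4ccccc4)c3)cc2)cc1 | intermediate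
28 | (1S,2S)-3-{(E)-[(2R,3R)-3-(3,5-dihydroxyphenyl)-2-(4-hydroxyphenyl)-2,3-dihydrobenzofuran-5-yl]methylidene}-2-(3,5-dihydroxyphenyl)-1-(4-hydroxyphenyl)indane-5,7-diol (CNP0184753.1) | Oc1ccc([C@H]2c3c(O)cc(O)cc3/C(=C/c3ccc4c(c3)[C@@H](c3cc(O)cc(O)c3)[C@H](c3ccc(O)cc3)O4)[C@@H]2c2cc(O)cc(O)c2)cc1 | target

## Step count and risks

Total: 16 steps. Longest linear sequence: 12 steps (steps 1–9, then 14–16); the indanone branch (steps 10–13) joins at step 14.

**Step 3 (key step).** The most likely failure is that the C3 iodane loses the C2 proton instead of rearranging (dehydrogenation to the flavone), or that C3 is simply methoxylated. Proton loss and solvent capture compete with a migration that the bromine meta to the migrating carbon slows slightly; a 2,3-shift of the C2 aryl group from the diaxial conformer is the third leak. The fallback separates oxidation from migration. Flavanone 4 is brominated with phenyltrimethylammonium tribromide in THF to the diequatorial (2S,3S)-3,6-dibromo-2-[4-(methylsulfonyloxy)phenyl]chroman-4-one F1. Trimethyl orthoformate and TsOH in methanol give the ketal (2S,3S)-3,6-dibromo-4,4-dimethoxy-2-[4-(methylsulfonyloxy)phenyl]chromane F2. AgBF4 in methanol then removes the equatorial bromide while the fused aryl carbon shifts, as in the rearrangement of α-halo aryl ketone ketals to 2-arylalkanoates, and aqueous work-up returns ester 7.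

**Step 6.** The stabilised benzylic radical may escape the iron centre and dimerise or abstract hydrogen before the aryl group is delivered, or the aryl group may arrive on both faces. The fallback makes the C–C bond in a two-electron step. Ester 9 undergoes decarboxylative borylation with bis(pinacolato)diboron (copper-catalysed or light-driven variants are known for such esters) to 2-[(2R,3R)-5-bromo-2-[4-(methylsulfonyloxy)phenyl]-2,3-dihydrobenzofuran-3-yl]-4,4,5,5-tetramethyl-1,3,2-dioxaborolane F3. Bromide 10 is lithiated with n-BuLi to [3,5-bis(benzyloxy)phenyl]lithium F4 and added to F3 at −78 °C to give the lithium aryl boronate complex F5. NBS then triggers the stereoretentive 1,2-shift of C3' from boron to the electron-rich aryl ring, which returns to 13.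

**Step 12.** Bromide may stay on palladium, so that the neutral, poorly selective pathway erodes the enantiomeric purity, and formate may reduce the aryl–palladium bond before it inserts. The fallback moves the enantioselective event to rhodium. Chalcone 21 undergoes Miyaura borylation (bis(pinacolato)diboron, PdCl2(dppf), KOAc) to (E)-1-[3,5-bis(benzyloxy)-2-(4,4,5,5-tetramethyl-1,3,2-dioxaborolan-2-yl)phenyl]-3-[4-(benzyloxy)phenyl]prop-2-en-1-one F6. Asymmetric intramolecular conjugate addition with [Rh(C2H4)2Cl]2, a chiral phosphoramidite and aqueous K3PO4, a known route to 3-aryl-1-indanones, returns to 22.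

**Step 15 (with step 14 behind it).** The tertiary benzylic sulfamate may ionise and lose the C2 proton, which would place the double bond in the ring and erase C2. A carbinol epimer from imperfect facial selectivity in step 14 would have C2–H syn to the leaving group and do the same. The fallback builds the alkene by sulfur extrusion, without a carbinol and without a benzylic organometallic reagent.
- Chloride 17 and potassium thioacetate give S-{[(2R,3R)-3-[3,5-bis(benzyloxy)phenyl]-2-[4-(benzyloxy)phenyl]-2,3-dihydrobenzofuran-5-yl]methyl} ethanethioate F7; K2CO3 in methanol frees the thiol [(2R,3R)-3-[3,5-bis(benzyloxy)phenyl]-2-[4-(benzyloxy)phenyl]-2,3-dihydrobenzofuran-5-yl]methanethiol F8.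
- Ketone 23 is reduced with NaBH4 to (1R,2S,3S)-4,6-bis(benzyloxy)-2-[3,5-bis(benzyloxy)phenyl]-3-[4-(benzyloxy)phenyl]indan-1-ol F9.
- Brief ionisation of F9 with trifluoroacetic acid in CH2Cl2 at 0 °C in the presence of F8 gives the (1S,2S,3S)-indan-1-yl benzylic sulfide F10, the thiol entering anti to the C2 aryl group.
- 3-Chloroperbenzoic acid oxidises F10 to the (1S,2S,3S)-sulfone F11.
- Ramberg–Bäcklund reaction (KOH, CCl4, t-BuOH) extrudes SO2 and returns to alkene 27 with the double bond fixed outside the ring.

## Further compounds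

F1 | step 3 | (2S,3S)-3,6-dibromo-2-[4-(methylsulfonyloxy)phenyl]chroman-4-one | O=C1[C@@H](Br)[C@H](c2ccc(OS(C)(=O)=O)cc2)Oc2ccc(Br)cc12
F2 | step 3 | (2S,3S)-3,6-dibromo-4,4-dimethoxy-2-[4-(methylsulfonyloxy)phenyl]chromane | COC1(OC)[C@@H](Br)[C@H](c2ccc(OS(C)(=O)=O)cc2)Oc2ccc(Br)cc12
F3 | step 6 | 2-[(2R,3R)-5-bromo-2-[4-(methylsulfonyloxy)phenyl]-2,3-dihydrobenzofuran-3-yl]-4,4,5,5-tetramethyl-1,3,2-dioxaborolane | Brc1ccc2c(c1)[C@@H](B1OC(C)(C)C(C)(C)O1)[C@H](c1ccc(OS(C)(=O)=O)cc1)O2
F4 | step 6 | [3,5-bis(benzyloxy)phenyl]lithium | [Li]c1cc(OCc2ccccc2)cc(OCc2ccccc2)c1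
F5 | step 6 | lithium [3,5-bis(benzyloxy)phenyl][(2R,3R)-5-bromo-2-[4-(methylsulfonyloxy)phenyl]-2,3-dihydrobenzofuran-3-yl](pinacolato)borate | [Li+].Brc1ccc2c(c1)[C@@H]([B-]1(c3cc(OCc4ccccc4)cc(OCc4ccccc4)c3)OC(C)(C)C(C)(C)O1)[C@H](c1ccc(OS(C)(=O)=O)cc1)O2
F6 | step 12 | (E)-1-[3,5-bis(benzyloxy)-2-(4,4,5,5-tetramethyl-1,3,2-dioxaborolan-2-yl)phenyl]-3-[4-(benzyloxy)phenyl]prop-2-en-1-one | O=C(/C=C/c1ccc(OCc2ccccc2)cc1)c1cc(OCc2ccccc2)cc(OCc2ccccc2)c1B1OC(C)(C)C(C)(C)O1
F7 | step 15 | S-{[(2R,3R)-3-[3,5-bis(benzyloxy)phenyl]-2-[4-(benzyloxy)phenyl]-2,3-dihydrobenzofuran-5-yl]methyl} ethanethioate | CC(=O)SCc1ccc2c(c1)[C@@H](c1cc(OCc3ccccc3)cc(OCc3ccccc3)c1)[C@H](c1ccc(OCc3ccccc3)cc1)O2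
F8 | step 15 | [(2R,3R)-3-[3,5-bis(benzyloxy)phenyl]-2-[4-(benzyloxy)phenyl]-2,3-dihydrobenzofuran-5-yl]methanethiol | SCc1ccc2c(c1)[C@@H](c1cc(OCc3ccccc3)cc(OCc3ccccc3)c1)[C@H](c1ccc(OCc3ccccc3)cc1)O2
F9 | step 15 | (1R,2S,3S)-4,6-bis(benzyloxy)-2-[3,5-bis(benzyloxy)phenyl]-3-[4-(benzyloxy)phenyl]indan-1-ol | c1ccc(COc2ccc([C@H]3c4c(OCc5ccccc5)cc(OCc5ccccc5)cc4[C@H](O)[C@@H]3c3cc(OCc4ccccc4)cc(OCc4ccccc4)c3)cc2)cc1
F10 | step 15 | (1S,2S,3S)-4,6-bis(benzyloxy)-2-[3,5-bis(benzyloxy)phenyl]-3-[4-(benzyloxy)phenyl]indan-1-yl [(2R,3R)-3-[3,5-bis(benzyloxy)phenyl]-2-[4-(benzyloxy)phenyl]-2,3-dihydrobenzofuran-5-yl]methyl sulfide | c1ccc(COc2ccc([C@H]3c4c(OCc5ccccc5)cc(OCc5ccccc5)cc4[C@@H](SCc4ccc5c(c4)[C@@H](c4cc(OCc6ccccc6)cc(OCc6ccccc6)c4)[C@H](c4ccc(OCc6ccccc6)cc4)O5)[C@@H]3c3cc(OCc4ccccc4)cc(OCc4ccccc4)c3)cc2)cc1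
F11 | step 15 | (1S,2S,3S)-4,6-bis(benzyloxy)-2-[3,5-bis(benzyloxy)phenyl]-3-[4-(benzyloxy)phenyl]indan-1-yl [(2R,3R)-3-[3,5-bis(benzyloxy)phenyl]-2-[4-(benzyloxy)phenyl]-2,3-dihydrobenzofuran-5-yl]methyl sulfone | c1ccc(COc2ccc([C@H]3c4c(OCc5ccccc5)cc(OCc5ccccc5)cc4[C@@H](S(=O)(=O)Cc4ccc5c(c4)[C@@H](c4cc(OCc6ccccc6)cc(OCc6ccccc6)c4)[C@H](c4ccc(OCc6ccccc6)cc4)O5)[C@@H]3c3cc(OCc4ccccc4)cc(OCc4ccccc4)c3)cc2)cc1
A1 | alternative 1 | (1S,2S)-3-(tert-butyldimethylsilyloxy)-2-(3,5-dimethoxyphenyl)-5-ethoxy-7-hydroxy-1-(4-methoxyphenyl)indane | CCOc1cc(O)c2c(c1)[C@H](O[Si](C)(C)C(C)(C)C)[C@H](c1cc(OC)cc(OC)c1)[C@H]2c1ccc(OC)cc1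
A2 | alternative 1 | 2-diazo-1-[5-(tert-butyldimethylsilyloxy)-4-(3,5-dimethoxyphenyl)-3-(4-methoxyphenyl)cyclopent-1-en-1-yl]ethan-1-one, configured as in A1 | O=C(C=[N+]=[N-])C1=C[C@H](c2ccc(OC)cc2)[C@@H](c2cc(OC)cc(OC)c2)[C@H]1O[Si](C)(C)C(C)(C)C
A3 | alternative 1 | ethoxyacetylene | CCOC#C
A4 | alternative 2 | methyl (2R,3R)-3-(3,5-dimethoxyphenyl)-2-(4-methoxyphenyl)-2,3-dihydrobenzofuran-5-carboxylate | COC(=O)c1ccc2c(c1)[C@@H](c1cc(OC)cc(OC)c1)[C@H](c1ccc(OC)cc1)O2
A5 | alternative 2 | (4S,5R)-4-(3,5-dimethoxyphenyl)-5-(4-methoxyphenyl)dihydrofuran-2(3H)-one | O=C1C[C@@H](c2cc(OC)cc(OC)c2)[C@H](c2ccc(OC)cc2)O1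
A6 | alternative 2 | (4S,5R)-4-(3,5-dimethoxyphenyl)-5-(4-methoxyphenyl)-2-(trimethylsilyloxy)-4,5-dihydrofuran | C[Si](C)(C)OC1=C[C@@H](c2cc(OC)cc(OC)c2)[C@H](c2ccc(OC)cc2)O1
A7 | alternative 2 | methyl coumalate | COC(=O)c1ccc(=O)oc1
A8 | alternative 3 | (S)-4,6-dimethoxy-3-(4-methoxyphenyl)indan-1-one | COc1ccc([C@H]2c3c(OC)cc(OC)cc3C(=O)C2)cc1
A9 | alternative 3 | rac-1-(3,5-dimethoxyphenyl)-3-(4-methoxyphenyl)prop-2-yn-1-ol | COc1ccc(C#CC(O)c2cc(OC)cc(OC)c2)cc1
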